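## The problem

The target, 23, is an unsymmetrical ether of two 2-(2-phenylethyl)chromone units. The upper unit is a 5,6,7,8-tetrahydrochromone whose ring A carries four contiguous oxygenated stereocentres, (5S,6S,7R,8S). O5 is bonded to C6' of a 7-hydroxy-2-(2-phenylethyl)chromone. The ring-A oxygens are 5,8-cis and 6,7-cis, with the two pairs trans to each other. Once C5 and C8 are set, the C6/C7 diol can be controlled from them, but the absolute sense must come from outside. The ether carbon C6' is meta to the acyl-bearing C4a' and para to O1', so nucleophilic aromatic substitution is not available, and O6' must be told apart from O7'. Three sensitivities govern the order of events: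
- Any intermediate with a hydrogen or enol at C4a next to the C5 aryloxy group loses the aryloxide by β-elimination.
- A ring A with C4a=C8a and C6=C7 together aromatises.
- A chromone is attacked or deprotonated (at the CH2 on C2) by hard bases.

The enabling feature is that C4a with its acyl carbon C4, and the oxygenated C8a, are the ipso and ortho carbons of benzoic acid. What remains, C5=C6–C7=C8, is a cisoid diene whose termini need two cis oxygens.

## Retrosynthesis

**C4a=C8a double bond (23 ⇒ 22 ⇒ 21 ⇒ 20).** The last bond made is the C4a=C8a double bond of the upper pyranone, by loss of water from the tertiary C4a–OH of 20 and the C8a–H. The alternative, a C8a ketone with C4a–H (a 2-acylcyclohexanone), would put an enolisable hydrogen β to the aryloxy group, so C4a stays fully substituted until the pyranone ring exists. In the trans-fused 20 the C4a–OH and C8a–H are trans-diaxial, which is what an anti elimination needs. The secondary hydroxyls and the phenol are masked as acetates for that step (21 ⇒ 22) and freed at the end (22 ⇒ 23).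

**O1–C2 bond (20 ⇒ 18, through 19).** The O1–C2 bond is cut to give ynone 18. An open-chain β-diketone closed under acid was rejected: once the acetonide is gone, the tertiary O4a–H would attack the distal carbonyl in a five-membered exo closure and give a spiro furanone. With the ynone under mild base only O8a–H can close, by a six-membered endo addition. O4a–H would need a five-membered endo closure, and O6–H or O8–H a seven-membered one.

**C3–C4 bond (18 ⇒ 16 + 17).** This is the addition of the lithium acetylide of 4-phenylbut-1-yne (17) to an N-methoxy-N-methylamide. The amide is carried instead of a methyl ester because the addition must stop at the ketone. The side chain goes on after the aryl ether, because a free O5–H next to an ynone would itself close a pyranone ring under the basic arylation conditions.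

**O5–C6' bond (16 ⇒ 9 + 15).** The cut is made on the aryl side, so the C5–O bond and its configuration are kept. Cutting C5–O instead would require substitution with inversion at a carbon next to the quaternary C4a. Since C6' is not activated for nucleophilic aromatic substitution, the forward step is a palladium-catalysed C–O coupling of alcohol 9 with bromochromone 15. Compound 15 comes from 2',4'-dihydroxyacetophenone (10) by bromination at C5' (11), C-acylation with 3-phenylpropanoyl chloride (12) to diketone 13, cyclodehydration to 14 and O7' protection.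

**C6–O, C7–O and the O5/O8 distinction (9 ⇒ 8 ⇒ 7 ⇒ 6).** The C6–O and C7–O bonds are cut back to the alkene of 7, since osmium adds anti to the two allylic oxygens. O5 and O8 are distinguished by silylating the less hindered O8 (6 ⇒ 7). Closing a γ-lactone from C4 onto O8 was considered and dropped: the lactone and the dioxolane would share the C4a–C8a bond as a trans-fused pair of five-membered rings.

**C5–O and C8–O (6 ⇒ 5 ⇒ 4).** Both bonds are cut together. Endoperoxide 5 is the [4+2] adduct of singlet oxygen and diene 4, and the acetonide of 4 decides the face.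

**Diene (4 ⇒ 3 ⇒ 2 ⇒ 1).** The diene is the acetonide amide of the cis-diol 2, which a benzoate dioxygenase strain makes from benzoic acid (1) as a single enantiomer.

## Roads not taken

**Alternative 1:** The cut is at C5–C6 and C7–C8. Irradiation of a formyl pyranone bearing a benzyloxymethyl group would give a dienol, trapped by a trans-bis(sulfonyl)alkene to give A1, an 8-benzyloxy-5-hydroxy-6,7-bis(phenylsulfonyl)tetrahydrochromone.
- Merits: the pyranone and its side chain exist from the start, and ring A closes in one step with no late dehydration. In this respect it is better than the chosen plan, which spends steps 13 to 17 on the pyranone.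
- Weak points: C6 and C7 arrive as trans sulfones where a cis diol is needed. Removing them passes through a 5,8-dioxygenated dihydrochromone that aromatises by loss of water or benzyl alcohol. The adduct is racemic unless further control is added. O5 would have to be arylated while it sits next to the pyranone enol ether, where it ionises and oxidises easily.
- Comparison: the chosen plan delivers the C5 and C8 oxygens with absolute configuration, and dihydroxylates C6=C7 while C4a and C8a are still sp3.

**Alternative 2:** The cut is at C4a–C5. A tetravalent titanium Lewis acid, TiCl3(Oi-Pr), would open an aryl 6-deoxyhex-5-enopyranoside and the titanium enolate would attack the aryloxy-stabilised oxocarbenium carbon (a Ferrier-type carbocyclisation with the aglycone kept), giving cyclohexanone A2.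
- Merits: the aryl ether is made as a phenol glycoside, which is easier than arylating a hindered alcohol, and C6 to C8 come from the chiral pool. In both respects it is better than the chosen plan.
- Weak points: A2 has a C4a methylene next to the C8a ketone. Introducing C4 means enolising toward C4a, β to the aryloxy group, and elimination of the aryloxide is then expected. The C5 configuration is set in the cyclisation and is not secured. Three benzyl ethers must be removed at the end beside an allylic-type C5–O bond.
- Comparison: the chosen plan has C4 attached from the first step and a C4a that cannot enolise.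

**Alternative 3:** The cut is at C8–C8a. A triazolium-derived carbene would turn the C8a aldehyde of a sugar-derived dialdehyde into an acyl anion equivalent that adds to the C8 aldehyde, giving hydroxy ketone A3.
- Merits: mild, metal-free, and C5 to C7 come from the chiral pool. It matches the chosen plan in mildness.
- Weak points: it must be selective as to which aldehyde becomes the nucleophile, and for the C8 configuration. The β-alkoxy aldehyde can eliminate under the amine base. A3 lacks both C4 and the aryl group. Adding C4 at C4a meets the same β-elimination as in Alternative 2, and O5 arylation after removal of the 4-methoxybenzyl group is the same hindered coupling as in the chosen plan.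
- Comparison: the chosen plan reaches the same oxygenation pattern in two steps from a diene that already holds C4.

Key step: step 4

Conventions: ring-A carbons keep the target locants throughout (C4 is the carbonyl carbon on C4a). β is the face of C4 on C4a; α is the face of the two oxygens from the enzymatic diol. Primed locants refer to the lower chromone.

Assumption: the Ralstonia eutropha B9 strain is taken as obtainable from a culture collection, so benzoic acid is the commercial starting material of ring A.

## Steps

Step 1
Reactants: 1 benzoic acid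
Product: 2 (1S,2R)-1,2-dihydroxycyclohexa-3,5-diene-1-carboxylic acid
Conditions: Ralstonia eutropha B9 whole cells, fructose, aerated mineral salts medium, pH 7, 30 °C
Reagents that add atoms: dioxygen, O=O
Why: Microbial arene cis-dihydroxylation; the benzoate dioxygenase adds both oxygens to the ipso and ortho carbons on one face, and the strain lacks the dehydrogenase that would rearomatise the diol, so the enzyme sets both stereocentres.

Step 2
Reactants: 2 cis-diol acid
Product: 3 (3aS,7aR)-2,2-dimethyl-3a,7a-dihydro-1,3-benzodioxole-3a-carboxylic acid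
Conditions: 2,2-dimethoxypropane, TsOH·H2O (cat.), acetone, rt, short reaction time
Reagents that add atoms: 2,2-dimethoxypropane, COC(C)(C)OC
Why: Acid-catalysed transketalisation of a cis-1,2-diol to the dioxolane; mild acid and short time should avoid dehydration to the arene.

Step 3
Reactants: 3 acetonide acid
Product: 4 (3aS,7aR)-N-methoxy-N,2,2-trimethyl-3a,7a-dihydro-1,3-benzodioxole-3a-carboxamide
Conditions: 1,1'-carbonyldiimidazole, CH2Cl2, rt; then MeNHOMe·HCl, rt
Reagents that add atoms: N,O-dimethylhydroxylamine hydrochloride, CNOC.Cl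
Why: Acyl imidazolide formation and aminolysis (Weinreb amide synthesis); no stereocentre is touched, and the amide allows a single later addition at C4.

Step 4
Reactants: 4 acetonide amide diene
Product: 5 endoperoxide of 4 (2,3-dioxabicyclo[2.2.2]oct-5-ene; O–O bridge on C5 and C8 on the β face; anti to the 4a,8a-acetonide)
Conditions: O2, tetraphenylporphyrin (cat.), CH2Cl2, visible light, −20 °C
Reagents that add atoms: dioxygen, O=O
Why: Energy transfer from the excited porphyrin gives singlet oxygen, which adds to the cisoid C5=C6–C7=C8 diene in a concerted suprafacial [4+2] cycloaddition, the reaction type known for acetonides of arene cis-dihydrodiols. The new six-membered 1,2-dioxane ring (O–C5–C6=C7–C8–O) closes by cycloaddition with both C–O bonds formed together, so the peroxide bridge can only be cis. C5 and C8 are the new stereocentres: their cis relation follows from suprafacial addition, and their sense from attack on the β face, away from the dioxolane whose endo methyl group and two allylic oxygens cover the α face. The step needs facial selectivity, which the cis-fused acetonide secures, and [4+2] over ene selectivity, which the ring-locked s-cis diene favours. Low temperature and a neutral medium should keep the diene from dimerising and the endoperoxide from base-induced Kornblum–DeLaMare opening.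

Step 5
Reactants: 5 endoperoxide
Product: 6 5β,8β-dihydroxy-4a,8a-O-isopropylidene-cyclohex-6-ene-4a-(N-methoxy-N-methylcarboxamide)
Conditions: thiourea, MeOH, rt
Reagents that add atoms: none
Why: Thiourea reduces the O–O bond by nucleophilic attack of sulfur; both C–O bonds stay, so the 5,8-cis-diol keeps the configuration set in step 4.

Step 6
Reactants: 6 5β,8β-diol
Product: 7 8β-O-tert-butyldimethylsilyl ether of 6 (5β-OH free)
Conditions: TBSCl, imidazole, DMF, −20 → 0 °C
Reagents that add atoms: tert-butyldimethylsilyl chloride, CC(C)(C)[Si](C)(C)Cl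
Why: Sterically controlled mono-silylation; O8 sits next to the C8a methine, whereas O5 sits next to the fully substituted C4a with the amide on its own face.

Step 7
Reactants: 7 8-O-silyl allylic alcohol
Product: 8 5β,6α,7α-triol (8β-OTBS; 4a,8a-acetonide)
Conditions: OsO4 (cat.), N-methylmorpholine N-oxide, acetone/H2O, rt
Reagents that add atoms: osmium tetroxide, O=[Os](=O)(=O)=O; N-methylmorpholine N-oxide, C[N+]1([O-])CCOCC1; water, O
Why: Catalytic syn-dihydroxylation (Upjohn conditions); osmium should add to the α face, anti to both allylic oxygen substituents at C5 and C8 and to the amide, giving the 6α,7α-diol.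

Step 8
Reactants: 8 5β,6α,7α-triol
Product: 9 4a,8a:6,7-di-O-isopropylidene 5β-alcohol (8β-OTBS)
Conditions: 2,2-dimethoxypropane, pyridinium p-toluenesulfonate (cat.), CH2Cl2, rt
Reagents that add atoms: 2,2-dimethoxypropane, COC(C)(C)OC
Why: Acetonide formation; only O6 and O7 are cis-vicinal, so O5 stays free as the single hydroxyl for the coupling.

Step 9
Reactants: 10 2',4'-dihydroxyacetophenone
Product: 11 5'-bromo-2',4'-dihydroxyacetophenone
Conditions: N-bromosuccinimide, MeCN, 0 °C → rt
Reagents that add atoms: N-bromosuccinimide, BrN1C(=O)CCC1=O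
Why: Electrophilic aromatic bromination; C5' is para to the 2'-hydroxyl and ortho to the 4'-hydroxyl, and less crowded than C3' between the two hydroxyls.

Step 10
Reactants: 11 5'-bromo-2',4'-dihydroxyacetophenone; 12 3-phenylpropanoyl chloride
Product: 14 6-bromo-7-hydroxy-2-(2-phenylethyl)-4H-chromen-4-one, via aryl diketone 13 (not isolated)
Conditions: LiN(SiMe3)2 (4 equiv), THF, −78 → −10 °C; 12, −78 °C → rt; then AcOH, H2SO4 (cat.), 95 °C
Reagents that add atoms: none
Why: The lithium enolate of the phenoxide-protected acetophenone is C-acylated by the acid chloride (the direct equivalent of a Baker–Venkataraman sequence), and acid then closes the chromone by cyclodehydration.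

Step 11
Reactants: 14 6-bromo-7-hydroxychromone
Product: 15 6-bromo-7-(methoxymethoxy)-2-(2-phenylethyl)-4H-chromen-4-one
Conditions: MOMCl, i-Pr2NEt, CH2Cl2, 0 °C → rt
Reagents that add atoms: chloromethyl methyl ether, COCCl
Why: O-alkylation of the phenol; the acetal survives base, palladium and the acetylide, and falls with the other acid-labile groups in step 14.

Step 12
Reactants: 9 5β-alcohol; 15 bromochromone
Product: 16 5β-O-aryl ether of 9 (aryl = 7-(methoxymethoxy)-4-oxo-2-(2-phenylethyl)-4H-chromen-6-yl)
Conditions: [Pd(C3H5)Cl]2 (cat.), RockPhos [2-(di-tert-butylphosphino)-3-methoxy-6-methyl-2',4',6'-triisopropylbiphenyl], Cs2CO3, toluene, 90 °C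
Reagents that add atoms: none
Why: Palladium-catalysed C–O cross-coupling of a secondary alcohol with an aryl bromide (Buchwald–Hartwig-type etherification); the bulky biaryl phosphine should favour C–O reductive elimination over β-hydride loss. The C5–O bond is not broken, so C5 keeps its configuration.

Step 13
Reactants: 16 aryl ether amide; 17 4-phenylbut-1-yne
Product: 18 ynone (C4a-bound 5-phenylpent-2-yn-1-one; otherwise as 16)
Conditions: 17, n-BuLi, THF, −78 °C; then 16, −78 → 0 °C; sat. aq. NH4Cl
Reagents that add atoms: none
Why: Weinreb ketone synthesis; the chelated tetrahedral adduct should stop the reaction at the ketone, and at low temperature the amide should react before the vinylogous-ester carbonyl of the chromone.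

Step 14
Reactants: 18 protected ynone
Product: 20 trans-fused 4a-hydroxy-2-(2-phenylethyl)-4a,5,6,7,8,8a-hexahydro-4H-chromen-4-one with 5β-O-(7-hydroxy-4-oxo-2-(2-phenylethyl)-4H-chromen-6-yl) and 6α,7α,8β-triol, via deprotected ynone 19 (not isolated)
Conditions: TFA/H2O (9:1), 0 °C → rt; evaporate; K2CO3, MeOH, 0 °C → rt
Reagents that add atoms: none
Why: Acid hydrolysis removes both acetonides, the silyl ether and the methoxymethyl ether; base then triggers the six-membered endo oxa-Michael addition of O8a–H to the ynone, a known route from β-hydroxy ynones to dihydropyranones. O4a–H would need a five-membered endo closure and O6–H or O8–H a seven-membered one, so only O8a should close. No stereocentre is formed or broken.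

Step 15
Reactants: 20 4a-hydroxy dihydropyranone
Product: 21 6,7,8,7'-tetra-O-acetate of 20 (4a-OH free)
Conditions: Ac2O, pyridine, rt
Reagents that add atoms: acetic anhydride, CC(=O)OC(C)=O
Why: Acetylation of the three secondary alcohols and the phenol; the tertiary α-ketol hydroxyl should not react without an acyl-transfer catalyst.

Step 16
Reactants: 21 tetraacetate
Product: 22 6,7,8,7'-tetra-O-acetate of 23
Conditions: SOCl2, pyridine, CH2Cl2, −20 → 0 °C
Reagents that add atoms: none
Why: Dehydration of a tertiary alcohol through its chlorosulfite by anti E2 elimination; in the trans-fused bicycle only the C8a–H is antiperiplanar to the axial C4a–O bond (the C5–H is gauche), so the double bond should form toward C8a and complete the pyranone.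

Step 17
Reactants: 22 tetraacetate
Product: 23 6-{[(5S,6S,7R,8S)-6,7,8-trihydroxy-4-oxo-2-(2-phenylethyl)-5,6,7,8-tetrahydro-4H-chromen-5-yl]oxy}-7-hydroxy-2-(2-phenylethyl)-4H-chromen-4-one
Conditions: K2CO3 (cat.), MeOH, 0 °C
Reagents that add atoms: none
Why: Base-catalysed transesterification (Zemplén-type deacetylation); no acid is used, which spares the C5–O bond next to the pyranone.

## Compound list

1 | benzoic acid | OC(=O)c1ccccc1 | starting material
2 | (1S,2R)-1,2-dihydroxycyclohexa-3,5-diene-1-carboxylic acid | OC(=O)[C@]1(O)C=CC=C[C@H]1O | intermediate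
3 | (3aS,7aR)-2,2-dimethyl-3a,7a-dihydro-1,3-benzodioxole-3a-carboxylic acid (acetonide of 2) | OC(=O)[C@]1(OC(C)(C)O2)C=CC=C[C@H]12 | intermediate
4 | (3aS,7aR)-N-methoxy-N,2,2-trimethyl-3a,7a-dihydro-1,3-benzodioxole-3a-carboxamide | CON(C)C(=O)[C@]1(OC(C)(C)O2)C=CC=C[C@H]12 | intermediate
5 | endoperoxide of 4: O–O bridge on C5 and C8 (β), anti to the 4a,8a-acetonide | CON(C)C(=O)[C@]1(OC(C)(C)O2)[C@H]3C=C[C@H](OO3)[C@H]12 | intermediate
6 | 5β,8β-dihydroxy-4a,8a-O-isopropylidene-cyclohex-6-ene-4a-(N-methoxy-N-methylcarboxamide) | CON(C)C(=O)[C@]1(OC(C)(C)O2)[C@H](O)C=C[C@H](O)[C@H]12 | intermediate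
7 | 8β-O-tert-butyldimethylsilyl ether of 6 | CON(C)C(=O)[C@]1(OC(C)(C)O2)[C@H](O)C=C[C@H](O[Si](C)(C)C(C)(C)C)[C@H]12 | intermediate
8 | 5β,6α,7α-triol with 8β-OTBS and 4a,8a-acetonide | CON(C)C(=O)[C@]1(OC(C)(C)O2)[C@H](O)[C@@H](O)[C@@H](O)[C@H](O[Si](C)(C)C(C)(C)C)[C@H]12 | intermediate
9 | 4a,8a:6,7-di-O-isopropylidene 5β-alcohol with 8β-OTBS | CON(C)C(=O)[C@]1(OC(C)(C)O2)[C@H](O)[C@@H](OC(C)(C)O3)[C@@H]3[C@H](O[Si](C)(C)C(C)(C)C)[C@H]12 | intermediate
10 | 2',4'-dihydroxyacetophenone | CC(=O)c1ccc(O)cc1O | starting material
11 | 5'-bromo-2',4'-dihydroxyacetophenone | CC(=O)c1cc(Br)c(O)cc1O | intermediate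
12 | 3-phenylpropanoyl chloride | O=C(Cl)CCc1ccccc1 | starting material
13 | 1-(5-bromo-2,4-dihydroxyphenyl)-5-phenylpentane-1,3-dione | O=C(CC(=O)CCc1ccccc1)c1cc(Br)c(O)cc1O | intermediate
14 | 6-bromo-7-hydroxy-2-(2-phenylethyl)-4H-chromen-4-one | O=c1cc(CCc2ccccc2)oc2cc(O)c(Br)cc12 | intermediate
15 | 6-bromo-7-(methoxymethoxy)-2-(2-phenylethyl)-4H-chromen-4-one | O=c1cc(CCc2ccccc2)oc2cc(OCOC)c(Br)cc12 | intermediate
16 | 5β-O-aryl ether of 9 (aryl = 7-(methoxymethoxy)-4-oxo-2-(2-phenylethyl)-4H-chromen-6-yl) | CON(C)C(=O)[C@]1(OC(C)(C)O2)[C@H](Oc4cc5c(=O)cc(CCc6ccccc6)oc5cc4OCOC)[C@@H](OC(C)(C)O3)[C@@H]3[C@H](O[Si](C)(C)C(C)(C)C)[C@H]12 | intermediate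
17 | 4-phenylbut-1-yne | C#CCCc1ccccc1 | starting material
18 | ynone: C4 ketone bearing the 4-phenylbut-1-ynyl group; ring A as in 16 | O=C(C#CCCc1ccccc1)[C@]1(OC(C)(C)O2)[C@H](Oc4cc5c(=O)cc(CCc6ccccc6)oc5cc4OCOC)[C@@H](OC(C)(C)O3)[C@@H]3[C@H](O[Si](C)(C)C(C)(C)C)[C@H]12 | intermediate
19 | fully deprotected ynone: 4a-OH and 8a-OH (α), 6α,7α,8β-triol, 5β-O-(7-hydroxychromon-6-yl) | O=C(C#CCCc1ccccc1)[C@]1(O)[C@H](Oc2cc3c(=O)cc(CCc4ccccc4)oc3cc2O)[C@@H](O)[C@@H](O)[C@H](O)[C@H]1O | intermediate
20 | trans-fused 4a-hydroxy-2-(2-phenylethyl)-4a,5,6,7,8,8a-hexahydro-4H-chromen-4-one: 4a-OH α, 8a-H β, 5β-O-(7-hydroxy-4-oxo-2-(2-phenylethyl)-4H-chromen-6-yl), 6α,7α,8β-triol | O=C1C=C(CCc2ccccc2)O[C@H]3[C@@]1(O)[C@H](Oc2cc4c(=O)cc(CCc5ccccc5)oc4cc2O)[C@@H](O)[C@@H](O)[C@@H]3O | intermediate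
21 | 6,7,8,7'-tetra-O-acetate of 20 | O=C1C=C(CCc2ccccc2)O[C@H]3[C@@]1(O)[C@H](Oc2cc4c(=O)cc(CCc5ccccc5)oc4cc2OC(C)=O)[C@@H](OC(C)=O)[C@@H](OC(C)=O)[C@@H]3OC(C)=O | intermediate
22 | 6,7,8,7'-tetra-O-acetate of 23 | O=c1cc(CCc2ccccc2)oc2c1[C@H](Oc1cc3c(=O)cc(CCc4ccccc4)oc3cc1OC(C)=O)[C@@H](OC(C)=O)[C@@H](OC(C)=O)[C@@H]2OC(C)=O | intermediate
23 | 6-{[(5S,6S,7R,8S)-6,7,8-trihydroxy-4-oxo-2-(2-phenylethyl)-5,6,7,8-tetrahydro-4H-chromen-5-yl]oxy}-7-hydroxy-2-(2-phenylethyl)-4H-chromen-4-one (CNP0248258.1) | O=c1cc(CCc2ccccc2)oc2c1[C@H](Oc1cc3c(=O)cc(CCc4ccccc4)oc3cc1O)[C@@H](O)[C@@H](O)[C@@H]2O | target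

## Step count and least certain steps

Total step count: 17. Longest linear sequence: 14 steps (steps 1 to 8 and 12 to 17, from benzoic acid to 23).

**Step 4 (key step).** The risks are erosion of facial selectivity, a competing ene reaction or diene dimerisation, and base- or heat-induced opening of the endoperoxide. Fallback: from 4, epoxidation with m-chloroperbenzoic acid (NaHCO3, CH2Cl2) anti to the acetonide would give the 7β,8β-epoxide F1. Zerovalent palladium, Pd(PPh3)4, with acetic acid would open this vinyl epoxide in the cis-1,4 sense (Tsuji–Trost-type double inversion) to the 5β-acetoxy-8β-alcohol F2. Silylation of O8 would give the 5-acetate 8-silyl ether F3, and K2CO3 in methanol would return the route at 7. This path also differentiates O5 from O8 without relying on sterics.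

**Step 12.** On this hindered axial alcohol, alkoxide transfer to palladium may be slow. β-Hydride loss would then oxidise C5 and reduce the aryl bromide. Fallback: form the ether before dihydroxylation on the less hindered allylic alcohol, with copper so that the allylic aryl ether is not ionised. From 15, halogen exchange (CuI, NaI, trans-N,N'-dimethylcyclohexane-1,2-diamine, dioxane) would give the aryl iodide F4. Ullmann-type coupling of 7 with F4 (CuI, 3,4,7,8-tetramethyl-1,10-phenanthroline, Cs2CO3, toluene) would give the allylic aryl ether F5. Dihydroxylation as in step 7 would give diol F6, whose acetonide formation as in step 8 returns the route at 16.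

**Step 16.** The chlorosulfite may ionise or be displaced instead of eliminating, or elimination may run toward C5 if the ring leaves the chair. Fallback: from 21, mesylation through the sulfene (MsCl, Et3N, CH2Cl2) would give the isolated tertiary mesylate F7. A separate base-induced anti elimination with 1,8-diazabicyclo[5.4.0]undec-7-ene in toluene would return the route at 22.

**Step 14.** The ynone may be hydrated during the acid stage, after which closure through O4a–H to a spiro furanone becomes possible, or retro-aldol cleavage may compete under base. Fallback: block O4a. From 18, after the acid stage, per-silylation of crude 19 (TESOTf, 2,6-lutidine) would give the hexakis(triethylsilyl) ether F8. Pyridinium p-toluenesulfonate and then K2CO3 in methanol should remove the phenolic and secondary silyl groups, leave the tertiary α-keto silyl ether, and close the ring to the 4a-O-triethylsilyl dihydropyranone F9. HF·pyridine would then return the route at 20.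

**Step 13.** The acetylide may attack or deprotonate the chromone, addition to the hindered amide may be sluggish, or the amide may lose formaldehyde by base-induced N–O cleavage. Fallback: from 16, reduction with Cp2Zr(H)Cl would give the aldehyde F10. Addition of 17 under Zn(OTf)2 and Et3N, which the chromone tolerates, would give the propargylic alcohol F11 as a mixture of C4 epimers. Oxidation with Dess–Martin periodinane would return the route at 18.

**Step 6.** Discrimination between O5 and O8 may be incomplete. Fallback: change the order so that the two hydroxyls differ more. From 6, dihydroxylation as in step 7 would give the tetrol F12, and acetonide formation the 5β,8β-diol F13, in which O5 is axial next to the quaternary carbon and O8 equatorial. Mono-silylation with TBSCl and imidazole then returns the route at 9.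

## Further compounds

F1 | step 4 | 7β,8β-epoxide of 4 (anti to the acetonide; C5=C6 retained) | CON(C)C(=O)[C@]1(OC(C)(C)O2)C=C[C@@H]3O[C@@H]3[C@H]12
F2 | step 4 | 5β-acetoxy-8β-hydroxy-cyclohex-6-ene analogue of 6 | CON(C)C(=O)[C@]1(OC(C)(C)O2)[C@H](OC(C)=O)C=C[C@H](O)[C@H]12
F3 | step 4 | 5β-acetate of 7 | CON(C)C(=O)[C@]1(OC(C)(C)O2)[C@H](OC(C)=O)C=C[C@H](O[Si](C)(C)C(C)(C)C)[C@H]12
F4 | step 12 | 6-iodo-7-(methoxymethoxy)-2-(2-phenylethyl)-4H-chromen-4-one | O=c1cc(CCc2ccccc2)oc2cc(OCOC)c(I)cc12
F5 | step 12 | 5β-O-aryl ether of 7 (allylic aryl ether; C6=C7 retained) | CON(C)C(=O)[C@]1(OC(C)(C)O2)[C@H](Oc4cc5c(=O)cc(CCc6ccccc6)oc5cc4OCOC)C=C[C@H](O[Si](C)(C)C(C)(C)C)[C@H]12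
F6 | step 12 | 6α,7α-diol from F5 | CON(C)C(=O)[C@]1(OC(C)(C)O2)[C@H](Oc4cc5c(=O)cc(CCc6ccccc6)oc5cc4OCOC)[C@@H](O)[C@@H](O)[C@H](O[Si](C)(C)C(C)(C)C)[C@H]12
F7 | step 16 | 4a-O-methanesulfonate of 21 | O=C1C=C(CCc2ccccc2)O[C@H]3[C@@]1(OS(C)(=O)=O)[C@H](Oc2cc4c(=O)cc(CCc5ccccc5)oc4cc2OC(C)=O)[C@@H](OC(C)=O)[C@@H](OC(C)=O)[C@@H]3OC(C)=O
F8 | step 14 | hexakis(triethylsilyl) ether of 19 | O=C(C#CCCc1ccccc1)[C@]1(O[Si](CC)(CC)CC)[C@H](Oc2cc3c(=O)cc(CCc4ccccc4)oc3cc2O[Si](CC)(CC)CC)[C@@H](O[Si](CC)(CC)CC)[C@@H](O[Si](CC)(CC)CC)[C@H](O[Si](CC)(CC)CC)[C@H]1O[Si](CC)(CC)CC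
F9 | step 14 | 4a-O-triethylsilyl ether of 20 | O=C1C=C(CCc2ccccc2)O[C@H]3[C@@]1(O[Si](CC)(CC)CC)[C@H](Oc2cc4c(=O)cc(CCc5ccccc5)oc4cc2O)[C@@H](O)[C@@H](O)[C@@H]3O
F10 | step 13 | C4 aldehyde corresponding to 16 | O=C[C@]1(OC(C)(C)O2)[C@H](Oc4cc5c(=O)cc(CCc6ccccc6)oc5cc4OCOC)[C@@H](OC(C)(C)O3)[C@@H]3[C@H](O[Si](C)(C)C(C)(C)C)[C@H]12
F11 | step 13 | C4 propargylic alcohol corresponding to 18 (mixture of C4 epimers) | OC(C#CCCc1ccccc1)[C@]1(OC(C)(C)O2)[C@H](Oc4cc5c(=O)cc(CCc6ccccc6)oc5cc4OCOC)[C@@H](OC(C)(C)O3)[C@@H]3[C@H](O[Si](C)(C)C(C)(C)C)[C@H]12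
F12 | step 6 | 5β,6α,7α,8β-tetrol with 4a,8a-acetonide | CON(C)C(=O)[C@]1(OC(C)(C)O2)[C@H](O)[C@@H](O)[C@@H](O)[C@H](O)[C@H]12
F13 | step 6 | 4a,8a:6,7-di-O-isopropylidene 5β,8β-diol | CON(C)C(=O)[C@]1(OC(C)(C)O2)[C@H](O)[C@@H](OC(C)(C)O3)[C@@H]3[C@H](O)[C@H]12
A1 | alternative 1 | 8-benzyloxy-5-hydroxy-6,7-bis(phenylsulfonyl)-5,6,7,8-tetrahydro-2-(2-phenylethyl)chromone | O=c1cc(CCc2ccccc2)oc2c1[C@H](O)[C@@H](S(=O)(=O)c1ccccc1)[C@H](S(=O)(=O)c1ccccc1)[C@@H]2OCc1ccccc1
A2 | alternative 2 | 3-aryloxy-4,5,6-tris(benzyloxy)cyclohexanone (aryl = 7-benzyloxy-4-oxo-2-(2-phenylethyl)-4H-chromen-6-yl) | O=C1C[C@H](Oc2cc3c(=O)cc(CCc4ccccc4)oc3cc2OCc2ccccc2)[C@@H](OCc2ccccc2)[C@@H](OCc2ccccc2)[C@@H]1OCc1ccccc1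
A3 | alternative 3 | 2-hydroxy-3,4-isopropylidenedioxy-5-(4-methoxybenzyloxy)cyclohexanone | O=C1C[C@H](OCc2ccc(OC)cc2)[C@@H](OC(C)(C)O3)[C@@H]3[C@@H]1O
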